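The synthesis rests on disconnecting the naphthalene ring that carries the C5' methoxy group (C5'–C8' plus the fusion atoms C4a' and C8a') from a benzene ring that already bears the finished (2S,4S)-chromanyl unit at C1' and the C4' methoxy group. Heating a 4-arylbut-3-enoic acid in Ac2O/NaOAc generates an aryl vinylketene whose six-electron electrocyclisation forms C4a'–C5', aromatises the new ring and installs the C5' oxygen as an acetate in one operation. The step exploits the fact that C4a', lying between C8a' and the methoxy-bearing C4', is the only free ortho carbon, because the other one, C1', holds the chromanyl group. The precursor is an (E)-4-(2-chromanyl-5-methoxyphenyl)but-3-enoic acid with the chroman phenol benzyl-protected.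

Key step: step 8

Locants: chroman O1, C2–C8a; naphthalene C1'–C8a', with C1' bearing the chromanyl group and C4' and C5' the methoxy groups.

Assumption: the (R)-antipode of DTBM-SEGPHOS is taken to direct copper hydride to the face of the chromone that gives the 2S centre; should the sense prove opposite, the (S)-ligand is used with no other change.

Assumption: (2-bromo-5-methoxyphenyl)methanol is purchased; it is also the NaBH4 reduction product of commercial 2-bromo-5-methoxybenzaldehyde.

Step 1
Reactants: 1 2',6'-dihydroxyacetophenone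
Product: 3 5-hydroxy-2-methyl-4H-chromen-4-one, via diketone 2 (not isolated)
Conditions: NaH, EtOAc, THF, reflux; then conc. HCl, AcOH, 80 °C
Reagents that add atoms: ethyl acetate, CCOC(C)=O
Why: Claisen condensation of the ketone enolate with ethyl acetate gives the 1,3-diketone, and acid-catalysed cyclodehydration of a phenol onto the new carbonyl closes the pyranone (either phenol gives the same chromone); no stereocentre is involved.

Step 2
Reactants: 3 5-hydroxy-2-methyl-4H-chromen-4-one
Product: 4 5-(benzyloxy)-2-methyl-4H-chromen-4-one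
Conditions: BnBr, K2CO3, DMF, 60 °C
Reagents that add atoms: benzyl bromide, BrCc1ccccc1
Why: Williamson ether synthesis, in which the chelated 5-OH is the only acidic site and is alkylated by an SN2 reaction once carbonate in warm DMF breaks the hydrogen bond.

Step 3
Reactants: 4 5-(benzyloxy)-2-methyl-4H-chromen-4-one
Product: 6 (S)-5-(benzyloxy)-2-methylchroman-4-one, via silyl enol ether 5 (not isolated)
Conditions: Cu(OAc)2·H2O (cat.), (R)-DTBM-SEGPHOS (cat.), (EtO)2MeSiH, toluene, 0 °C; then 1 M HCl, THF, 0 °C
Reagents that add atoms: none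
Why: Asymmetric conjugate reduction by a bisphosphine-ligated copper hydride, in which hydride is delivered to C2 on the face selected by the chiral ligand (this sets 2S) and the enolate is held as silyl enol ether 5, so the ketone is neither reduced further nor exposed as a free enolate before mild acid hydrolysis.

Step 4
Reactants: 6 (S)-5-(benzyloxy)-2-methylchroman-4-one; 7 (2-bromo-5-methoxyphenyl)methanol
Product: 10 (2S)-5-(benzyloxy)-4-[2-(hydroxymethyl)-4-methoxyphenyl]-2-methylchroman-4-ol (mixture of C4 epimers), via dilithio reagent 8 (not isolated), via organocerium reagent 9 (not isolated)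
Conditions: 7, n-BuLi (2 equiv per 7), THF, −78 °C; CeCl3, −78 °C; then 6, −78 → −20 °C; aq. NH4Cl
Reagents that add atoms: none
Why: 1,2-Addition of an organocerium reagent to a ketone, where the weakly basic, oxophilic aryl–cerium species adds to the hindered carbonyl without enolisation, so the retro-oxa-Michael opening that would erode C2 is avoided; the configuration of the new carbinol centre C4 does not matter because it is planarised in step 5.

Step 5
Reactants: 10 (2S)-5-(benzyloxy)-4-[2-(hydroxymethyl)-4-methoxyphenyl]-2-methylchroman-4-ol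
Product: 11 {2-[(2S,4S)-5-(benzyloxy)-2-methylchroman-4-yl]-5-methoxyphenyl}methanol
Conditions: Et3SiH, CF3CO2H, CH2Cl2, −20 → 0 °C; then aq. NaHCO3–MeOH
Reagents that add atoms: none
Why: Ionic hydrogenation, in which CF3CO2H ionises the tertiary doubly benzylic alcohol to a C4 cation stabilised by the para-methoxyphenyl ring and the two ortho oxygens of the chroman benzo ring, and Et3SiH delivers hydride along the pseudo-axial trajectory of the half-chair that keeps the C2 methyl group equatorial, so the new C4–H is cis to C2–H and the aryl and methyl groups should end up cis (4S); the primary benzylic alcohol, meta to its methoxy group, does not ionise, can trap the cation only reversibly, and is freed from any trifluoroacetate in the bicarbonate–methanol work-up.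

Step 6
Reactants: 11 {2-[(2S,4S)-5-(benzyloxy)-2-methylchroman-4-yl]-5-methoxyphenyl}methanol
Product: 12 2-[(2S,4S)-5-(benzyloxy)-2-methylchroman-4-yl]-5-methoxybenzaldehyde
Conditions: Dess–Martin periodinane, CH2Cl2, rt
Reagents that add atoms: none
Why: Dess–Martin oxidation of a primary benzylic alcohol to the aldehyde under neutral conditions that leave the benzyl ether, the diarylmethine C4–H and both stereocentres untouched.

Step 7
Reactants: 12 2-[(2S,4S)-5-(benzyloxy)-2-methylchroman-4-yl]-5-methoxybenzaldehyde; 13 (2-carboxyethyl)triphenylphosphonium bromide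
Product: 15 (E)-4-{2-[(2S,4S)-5-(benzyloxy)-2-methylchroman-4-yl]-5-methoxyphenyl}but-3-enoic acid, via ylide carboxylate 14 (not isolated)
Conditions: 13, NaN(SiMe3)2 (2 equiv), THF, −78 → 0 °C; then 12, −78 °C → rt; aq. HCl
Reagents that add atoms: none
Why: Wittig olefination, in which the preformed ylide carboxylate adds to the non-enolisable aldehyde at low temperature and should give mainly the E-alkene, as is usual for carboxylate-bearing ylides with aryl aldehydes; the geometry is not critical because both isomers converge in step 8, and no free amide base remains to touch the C4–H.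

Step 8
Reactants: 15 (E)-4-{2-[(2S,4S)-5-(benzyloxy)-2-methylchroman-4-yl]-5-methoxyphenyl}but-3-enoic acid
Product: 20 5-[(2S,4S)-5-(benzyloxy)-2-methylchroman-4-yl]-8-methoxynaphthalen-1-yl acetate, via mixed anhydride 16 (not isolated), via aryl vinylketene 17 (not isolated), via 8aH-dienone 18 (not isolated), via naphthol 19 (not isolated)
Conditions: Ac2O, NaOAc, reflux (ca. 140 °C)
Reagents that add atoms: acetic anhydride, CC(=O)OC(C)=O
Why: Acetic anhydride converts the acid into mixed anhydride 16, acetate removes an α-proton and acetate is expelled to give the vinylketene, and rotation about the former alkene bond in the delocalised dienolate populates the Z isomer 17. The ketene C=C, the cis alkene and the C8a'=C4a' bond of the benzene ring form a hexatriene that undergoes thermal disrotatory six-electron electrocyclisation, closing one six-membered carbocycle through the new C5'–C4a' bond to give dienone 18, which enolises to naphthol 19 and is acetylated by the excess anhydride. The closest known reaction type is the Ac2O/NaOAc benzannulation of 4-arylbut-3-enoic acids and Stobbe half-esters to 1-naphthyl acetates. No lasting stereocentre is created (the sp3 centre C4a' of 18 is lost on aromatisation), and C2 and C4 of the chroman lie away from the reacting atoms and are not epimerisable in the acetate buffer. The only selectivity required is the site of ring closure, and the substrate secures it: of the two carbons ortho to the side chain, C1' bears the chromanyl group, so closure can occur only at the carbon next to the C4' methoxy group, which gives the peri 4',5'-dioxygenation pattern.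

Step 9
Reactants: 20 5-[(2S,4S)-5-(benzyloxy)-2-methylchroman-4-yl]-8-methoxynaphthalen-1-yl acetate
Product: 22 (2S,4S)-5-(benzyloxy)-4-(4,5-dimethoxynaphthalen-1-yl)-2-methylchroman, via potassium naphtholate 21 (not isolated)
Conditions: K2CO3, MeOH, rt; evaporate; then MeI, DMF, 40 °C
Reagents that add atoms: iodomethane, CI
Why: Carbonate-mediated methanolysis (transesterification) of the aryl acetate releases the naphthol directly as its potassium salt 21, which undergoes Williamson O-methylation with iodomethane in DMF; because the salt is alkylated in the same flask, the oxidation-prone free peri-methoxynaphthol is never handled.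

Step 10
Reactants: 22 (2S,4S)-5-(benzyloxy)-4-(4,5-dimethoxynaphthalen-1-yl)-2-methylchroman
Product: 23 Cladonaphchrom B, (2S,4S)-4-(4,5-dimethoxynaphthalen-1-yl)-2-methylchroman-5-ol
Conditions: H2 (1 atm), Pd/C, EtOAc–MeOH, rt
Reagents that add atoms: none
Why: Catalytic hydrogenolysis of the benzyl aryl ether over Pd/C cleaves only the benzylic C–O bond, since the C2–O bond is not benzylic, C4 carries no heteroatom, and the aryl methyl ethers and the naphthalene are inert at atmospheric pressure and room temperature.

Compound list

1 | 2',6'-dihydroxyacetophenone | CC(=O)c1c(O)cccc1O | starting material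
2 | 1-(2,6-dihydroxyphenyl)butane-1,3-dione | CC(=O)CC(=O)c1c(O)cccc1O | intermediate (not isolated)
3 | 5-hydroxy-2-methyl-4H-chromen-4-one | Cc1cc(=O)c2c(O)cccc2o1 | intermediate
4 | 5-(benzyloxy)-2-methyl-4H-chromen-4-one | Cc1cc(=O)c2c(OCc3ccccc3)cccc2o1 | intermediate
5 | (S)-{[5-(benzyloxy)-2-methyl-2H-chromen-4-yl]oxy}diethoxy(methyl)silane | CCO[Si](C)(OCC)OC1=C[C@H](C)Oc2cccc(OCc3ccccc3)c21 | intermediate (not isolated)
6 | (S)-5-(benzyloxy)-2-methylchroman-4-one | O=C1C[C@H](C)Oc2cccc(OCc3ccccc3)c21 | intermediate
7 | (2-bromo-5-methoxyphenyl)methanol | OCc1cc(OC)ccc1Br | starting material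
8 | lithium (2-lithio-5-methoxyphenyl)methanolate | [Li]OCc1cc(OC)ccc1[Li] | intermediate (not isolated)
9 | [2-(lithiooxymethyl)-4-methoxyphenyl]cerium dichloride | [Li]OCc1cc(OC)ccc1[Ce](Cl)Cl | intermediate (not isolated)
10 | (2S)-5-(benzyloxy)-4-[2-(hydroxymethyl)-4-methoxyphenyl]-2-methylchroman-4-ol, C4 configuration not defined | OCc1cc(OC)ccc1C1(O)C[C@H](C)Oc2cccc(OCc3ccccc3)c21 | intermediate
11 | {2-[(2S,4S)-5-(benzyloxy)-2-methylchroman-4-yl]-5-methoxyphenyl}methanol (2,4-cis) | OCc1cc(OC)ccc1[C@@H]1C[C@H](C)Oc2cccc(OCc3ccccc3)c21 | intermediate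
12 | 2-[(2S,4S)-5-(benzyloxy)-2-methylchroman-4-yl]-5-methoxybenzaldehyde | O=Cc1cc(OC)ccc1[C@@H]1C[C@H](C)Oc2cccc(OCc3ccccc3)c21 | intermediate
13 | (2-carboxyethyl)triphenylphosphonium bromide | OC(=O)CC[P+](c1ccccc1)(c1ccccc1)c1ccccc1.[Br-] | starting material
14 | sodium 3-(triphenyl-λ5-phosphanylidene)propanoate | [Na+].[O-]C(=O)CC=P(c1ccccc1)(c1ccccc1)c1ccccc1 | intermediate (not isolated)
15 | (E)-4-{2-[(2S,4S)-5-(benzyloxy)-2-methylchroman-4-yl]-5-methoxyphenyl}but-3-enoic acid | COc1ccc([C@@H]2C[C@H](C)Oc3cccc(OCc4ccccc4)c32)c(/C=C/CC(=O)O)c1 | intermediate (key-step precursor)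
16 | acetic (E)-4-{2-[(2S,4S)-5-(benzyloxy)-2-methylchroman-4-yl]-5-methoxyphenyl}but-3-enoic anhydride | COc1ccc([C@@H]2C[C@H](C)Oc3cccc(OCc4ccccc4)c32)c(/C=C/CC(=O)OC(C)=O)c1 | intermediate (not isolated)
17 | (3Z)-4-{2-[(2S,4S)-5-(benzyloxy)-2-methylchroman-4-yl]-5-methoxyphenyl}buta-1,3-dien-1-one | COc1ccc([C@@H]2C[C@H](C)Oc3cccc(OCc4ccccc4)c32)c(/C=C\C=C=O)c1 | intermediate (not isolated)
18 | 5-[(2S,4S)-5-(benzyloxy)-2-methylchroman-4-yl]-8-methoxynaphthalen-1(8aH)-one, C8a not defined | COC1=CC=C([C@@H]2C[C@H](C)Oc3cccc(OCc4ccccc4)c32)C2=CC=CC(=O)C12 | intermediate (not isolated)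
19 | 5-[(2S,4S)-5-(benzyloxy)-2-methylchroman-4-yl]-8-methoxynaphthalen-1-ol | COc1ccc([C@@H]2C[C@H](C)Oc3cccc(OCc4ccccc4)c32)c2cccc(O)c12 | intermediate (not isolated)
20 | 5-[(2S,4S)-5-(benzyloxy)-2-methylchroman-4-yl]-8-methoxynaphthalen-1-yl acetate | CC(=O)Oc1cccc2c([C@@H]3C[C@H](C)Oc4cccc(OCc5ccccc5)c43)ccc(OC)c12 | intermediate (key-step product)
21 | potassium 5-[(2S,4S)-5-(benzyloxy)-2-methylchroman-4-yl]-8-methoxynaphthalen-1-olate | [K+].[O-]c1cccc2c([C@@H]3C[C@H](C)Oc4cccc(OCc5ccccc5)c43)ccc(OC)c12 | intermediate (not isolated)
22 | (2S,4S)-5-(benzyloxy)-4-(4,5-dimethoxynaphthalen-1-yl)-2-methylchroman | COc1cccc2c([C@@H]3C[C@H](C)Oc4cccc(OCc5ccccc5)c43)ccc(OC)c12 | intermediate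
23 | Cladonaphchrom B, (2S,4S)-4-(4,5-dimethoxynaphthalen-1-yl)-2-methylchroman-5-ol | COc1cccc2c([C@@H]3C[C@H](C)Oc4cccc(O)c43)ccc(OC)c12 | target

Total step count: 10. Longest linear sequence: 10 steps (1 → 23); 7 and 13 are purchased and enter at steps 4 and 7.

Steps most likely to fail

Step 8. Equilibration of the E-alkene to the cis geometry through the dienolate may be slower than oligomerisation of the ketene, and closure onto the carbon squeezed between the side chain and the methoxy group may stall, so that material is lost to polymeric anhydride and ketene products. The fallback sets out from 15, comes back at 21, and replaces the pericyclic closure by a Friedel–Crafts acylation on the same free ortho carbon. Diimide reduction of the alkene (2-nitrobenzenesulfonyl hydrazide, Et3N, CH2Cl2, rt) should give 4-{2-[(2S,4S)-5-(benzyloxy)-2-methylchroman-4-yl]-5-methoxyphenyl}butanoic acid F1 with the benzyl ether intact. Intramolecular acylation through the mixed trifluoroacetic anhydride ((CF3CO)2O, CH2Cl2, 0 °C) should give the tetralone 5-[(2S,4S)-5-(benzyloxy)-2-methylchroman-4-yl]-8-methoxy-3,4-dihydronaphthalen-1(2H)-one F2. Aerobic palladium-catalysed dehydrogenation of the cyclic ketone (Pd(OCOCF3)2, 2-(dimethylamino)pyridine, TsOH, O2, DMSO, 80 °C) should then deliver naphthol 19, here as an isolated compound. K2CO3 in DMF should convert it into potassium naphtholate 21, which is methylated with MeI exactly as in the second stage of step 9.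

Step 4. The aryl nucleophile has to attack a carbonyl shielded by the peri benzyloxy group while itself carrying an ortho substituent; slow addition would allow enolisation, and the enolate can open by a retro-oxa-Michael reaction, which would erode the C2 configuration or simply return ketone. The fallback sets out from 6, comes back at 11, and forms the C4–aryl bond by cross-coupling. O-Triflation without an enolate (Tf2O, 2,6-di-tert-butyl-4-methylpyridine, CH2Cl2, 0 °C) should give (S)-5-(benzyloxy)-2-methyl-2H-chromen-4-yl trifluoromethanesulfonate F3. Suzuki–Miyaura coupling with commercial (2-formyl-4-methoxyphenyl)boronic acid (Pd(PPh3)4, K3PO4, dioxane–H2O, 80 °C) should give 2-[(S)-5-(benzyloxy)-2-methyl-2H-chromen-4-yl]-5-methoxybenzaldehyde F4, and NaBH4 in MeOH the alcohol {2-[(S)-5-(benzyloxy)-2-methyl-2H-chromen-4-yl]-5-methoxyphenyl}methanol F5. Treatment with Et3SiH/CF3CO2H protonates the chromene at C3 to the same C4 cation as in step 5 and should give 11 with the same cis selectivity.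

Step 7. Under base the phosphonium salt can fragment by loss of Ph3P from its β-carboxyethyl group, and attack of the remaining ylide on the ortho-hindered aldehyde may be slow, so conversion may be poor. The fallback sets out from 12, comes back at 15, and builds the alkene by metathesis. Methylenation (Ph3PCH3Br, KOt-Bu, THF, 0 °C) should give (2S,4S)-5-(benzyloxy)-4-(4-methoxy-2-vinylphenyl)-2-methylchroman F6. Cross-metathesis with but-3-enoic acid (second-generation Hoveyda–Grubbs catalyst, CH2Cl2, 40 °C) should then give the E-acid 15.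

Further compounds

F1 | step 8 | 4-{2-[(2S,4S)-5-(benzyloxy)-2-methylchroman-4-yl]-5-methoxyphenyl}butanoic acid | COc1ccc([C@@H]2C[C@H](C)Oc3cccc(OCc4ccccc4)c32)c(CCCC(=O)O)c1
F2 | step 8 | 5-[(2S,4S)-5-(benzyloxy)-2-methylchroman-4-yl]-8-methoxy-3,4-dihydronaphthalen-1(2H)-one | COc1ccc([C@@H]2C[C@H](C)Oc3cccc(OCc4ccccc4)c32)c2CCCC(=O)c12
F3 | step 4 | (S)-5-(benzyloxy)-2-methyl-2H-chromen-4-yl trifluoromethanesulfonate | FC(F)(F)S(=O)(=O)OC1=C[C@H](C)Oc2cccc(OCc3ccccc3)c21
F4 | step 4 | 2-[(S)-5-(benzyloxy)-2-methyl-2H-chromen-4-yl]-5-methoxybenzaldehyde | O=Cc1cc(OC)ccc1C1=C[C@H](C)Oc2cccc(OCc3ccccc3)c21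
F5 | step 4 | {2-[(S)-5-(benzyloxy)-2-methyl-2H-chromen-4-yl]-5-methoxyphenyl}methanol | OCc1cc(OC)ccc1C1=C[C@H](C)Oc2cccc(OCc3ccccc3)c21
F6 | step 7 | (2S,4S)-5-(benzyloxy)-4-(4-methoxy-2-vinylphenyl)-2-methylchroman | C=Cc1cc(OC)ccc1[C@@H]1C[C@H](C)Oc2cccc(OCc3ccccc3)c21
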